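1. CNP0111480.1 (germacrane numbering: ring C1–C10, C11 on C7 carrying C12 and C13, C14 on C10, C15 on C4) ⇐ PMB cleavage at O13, tigloylation at O8 and CBS reduction of the 8-oxo macrocycle 18 ⇐ Lemieux–Johnson cleavage of the 8-methylidene macrocycle 17.
2. Ten-membered ring (formed last): C7–C8 bond by intramolecular Stille–Kelly coupling of the C7 iodide with the C8 bromoalkene of 16.
3. Butenolide ring O–C6–C7=C11–C12 (formed third, key step): C11–C12 from CO, then the C6–O bond by iodolactonisation of the 2,3-allenoic acid made in the same flask from propargylic mesylate 14.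
4. Enabling feature: the O-bearing sp3 ring carbon C6 adjoins the tetrasubstituted ring alkene C7=C11 that carries C12, so the butenolide is the retron of an allene C6=C7=C11 with a C12 carboxyl; C6 is therefore the carbinol carbon of a C7≡C11 propargylic alcohol, and the iodine left on C7 serves the macrocyclisation.
5. Oxiranes C4–C5 (Sharpless, formed first) and C1–C10 (Shi, second) are set on an acyclic chain from geranyl acetate; the C6–C7 bond comes from acetylide addition to epoxy aldehyde 11.

Key step: step 12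

Remark: B-bromo-9-BBN, hexamethylditin, the D-fructose-derived epoxidation ketone and 4-methoxybenzyl propargyl ether 12 are taken as purchasable (12 is otherwise one Williamson step from propargyl alcohol).
Remark: the ester residue is taken as tiglate, (E)-2-methylbut-2-enoate, as the SMILES specifies.

Step 1
Reactants: 1 geranyl acetate
Product: 2 (2E,6E)-8-hydroxy-3,7-dimethylocta-2,6-dien-1-yl acetate
Conditions: SeO2 (cat.), t-BuOOH, salicylic acid (cat.), CH2Cl2, rt
Reagents that add atoms: tert-butyl hydroperoxide, CC(C)(C)OO (terminal oxidant, oxygen relayed by SeO2)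
Why: Riley allylic oxidation (ene reaction, then [2,3]-sigmatropic shift) should hydroxylate the (E)-methyl group of the electron-rich terminal alkene, the acetate-bearing alkene being deactivated.

Step 2
Reactants: 2 (2E,6E)-8-hydroxy-3,7-dimethylocta-2,6-dien-1-yl acetate
Product: 3 (2E,6E)-8-bromo-3,7-dimethylocta-2,6-dien-1-yl acetate
Conditions: CBr4, PPh3, CH2Cl2, 0 °C
Reagents that add atoms: tetrabromomethane, BrC(Br)(Br)Br
Why: The Appel reaction converts the primary allylic alcohol into the bromide under neutral conditions without allylic transposition.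

Step 3
Reactants: 3 (2E,6E)-8-bromo-3,7-dimethylocta-2,6-dien-1-yl acetate, 4 ethynyltrimethylsilane
Product: 5 (2E,6E)-3,7-dimethyl-10-(trimethylsilyl)deca-2,6-dien-9-yn-1-yl acetate
Conditions: CuI (20 mol %), NaI (cat.), K2CO3, DMF, rt
Reagents that add atoms: none
Why: Copper-acetylide alkynylation of the allylic bromide at its unhindered primary carbon should give the linear skipped enyne with both E-alkenes and the acetate intact.

Step 4
Reactants: 5 (2E,6E)-3,7-dimethyl-10-(trimethylsilyl)deca-2,6-dien-9-yn-1-yl acetate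
Product: 6 (2E,6E)-3,7-dimethyldeca-2,6-dien-9-yn-1-yl acetate
Conditions: AgNO3 (10 mol %), acetone/H2O, rt, dark
Reagents that add atoms: none
Why: Silver-catalysed protodesilylation cleaves only the C(sp)–Si bond and keeps the acetate that shields the C6 oxygen during step 5.

Step 5
Reactants: 6 (2E,6E)-3,7-dimethyldeca-2,6-dien-9-yn-1-yl acetate
Product: 7 (2E,6E)-9-bromo-3,7-dimethyldeca-2,6,9-trien-1-yl acetate
Conditions: B-bromo-9-BBN, CH2Cl2, 0 °C; then AcOH
Reagents that add atoms: B-bromo-9-borabicyclo[3.3.1]nonane, BrB1C2CCCC1CCC2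
Why: Haloboration–protodeboronation puts bromine on the internal alkyne carbon by syn addition of B–Br and then replaces boron by hydrogen, while the trisubstituted alkenes do not react.

Step 6
Reactants: 7 (2E,6E)-9-bromo-3,7-dimethyldeca-2,6,9-trien-1-yl acetate
Product: 8 (2E,6E)-9-bromo-3,7-dimethyldeca-2,6,9-trien-1-ol
Conditions: K2CO3 (cat.), MeOH, 0 °C to rt
Reagents that add atoms: none
Why: Base-catalysed transesterification (methanolysis of the acetate) frees the allylic alcohol that directs step 7.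

Step 7
Reactants: 8 (2E,6E)-9-bromo-3,7-dimethyldeca-2,6,9-trien-1-ol
Product: 9 {(2R,3R)-3-[(3E)-6-bromo-4-methylhepta-3,6-dien-1-yl]-3-methyloxiran-2-yl}methanol
Conditions: Ti(OiPr)4 (10 mol %), D-(−)-diethyl tartrate (12 mol %), t-BuOOH, 4 Å MS, CH2Cl2, −20 °C
Reagents that add atoms: tert-butyl hydroperoxide, CC(C)(C)OO
Why: In the Sharpless asymmetric epoxidation the titanium–D-(−)-tartrate complex binds the allylic alcohol and delivers oxygen to one face of the C4=C5 alkene only, which sets C4 and C5 (both R) and leaves the non-allylic alkenes untouched.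

Step 8
Reactants: 9 {(2R,3R)-3-[(3E)-6-bromo-4-methylhepta-3,6-dien-1-yl]-3-methyloxiran-2-yl}methanol
Product: 10 bis-epoxy alcohol [(2R,3R)-3-{2-[(2R,3R)-3-(2-bromoprop-2-en-1-yl)-3-methyloxiran-2-yl]ethyl}-3-methyloxiran-2-yl]methanol
Conditions: 1,2:4,5-di-O-isopropylidene-β-D-erythro-2,3-hexodiulo-2,6-pyranose (30 mol %), KHSO5 (as 2KHSO5·KHSO4·K2SO4), K2CO3, Bu4NHSO4 (cat.), MeCN/CH2(OMe)2/aq. borate buffer pH 10.5, 0 °C
Reagents that add atoms: potassium peroxymonosulfate, [K+].[O-]S(=O)(=O)OO
Why: In the Shi epoxidation the dioxirane of the D-fructose-derived ketone epoxidises the remaining E-trisubstituted alkene through a spiro transition state to the (R,R)-oxirane, so C1 and C10 are set by the catalyst, while the electron-poor 2-bromoalkene is inert.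

Step 9
Reactants: 10 bis-epoxy alcohol
Product: 11 bis-epoxy aldehyde (2S,3R)-3-{2-[(2R,3R)-3-(2-bromoprop-2-en-1-yl)-3-methyloxiran-2-yl]ethyl}-3-methyloxirane-2-carbaldehyde
Conditions: TEMPO (10 mol %), PhI(OAc)2, CH2Cl2, rt
Reagents that add atoms: none
Why: The TEMPO/PhI(OAc)2 oxidation (oxoammonium mechanism) stops at the aldehyde and is mild enough for an α,β-epoxy aldehyde.

Step 10
Reactants: 11 bis-epoxy aldehyde, 12 4-methoxybenzyl propargyl ether
Product: 13 anti epoxy propargylic alcohol (1R)-1-[(2R,3R)-3-{2-[(2R,3R)-3-(2-bromoprop-2-en-1-yl)-3-methyloxiran-2-yl]ethyl}-3-methyloxiran-2-yl]-4-[(4-methoxyphenyl)methoxy]but-2-yn-1-ol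
Conditions: 12, n-BuLi, THF, −78 °C; then 11, −78 °C; then H2O
Reagents that add atoms: none
Why: Acetylide addition under Felkin–Anh control (nucleophile anti to the epoxide C–O bond) should favour the anti epoxy alcohol with the (R)-carbinol at C6, the stereocentre relayed in step 12, and the minor syn isomer is removed by chromatography.

Step 11
Reactants: 13 anti epoxy propargylic alcohol
Product: 14 (1R)-propargylic methanesulfonate of 13
Conditions: MsCl, Et3N, CH2Cl2, −40 °C; used crude
Reagents that add atoms: methanesulfonyl chloride, CS(=O)(=O)Cl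
Why: O-Sulfonylation of the secondary propargylic alcohol forms only an O–S bond, so the C6 configuration is retained and the leaving group for the SN2′ event is installed.

Step 12
Reactants: 14 (1R)-propargylic methanesulfonate
Product: 16 (5R)-4-iodobutenolide bearing the bis-epoxide chain at C5 and the PMB-oxymethyl group at C3, via allenoic acid 15 (not isolated)
Conditions: Pd(PPh3)4 (5 mol %), CO (1 atm), 2,6-lutidine, THF/H2O (10:1), 0 °C to rt; then I2, NaHCO3, 0 °C, dark
Reagents that add atoms: carbon monoxide, [C-]#[O+]; water, O; iodine, II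
Why: Zerovalent palladium displaces the mesylate anti (SN2′) to an allenylpalladium that inserts CO and is hydrolysed to the axially chiral 2,3-allenoic acid 15, after which iodine (which also destroys the palladium catalyst) activates the C6=C7 bond on the face remote from the carboxylate and the carboxylate oxygen closes onto C6 while iodine stays on C7. The closest known reaction types are the palladium-catalysed hydroxycarbonylation of propargylic mesylates to allenoic acids and the iodolactonisation of 2,3-allenoic acids to 4-iodobutenolides, each with transfer of chirality. The butenolide is the only ring closed, by 5-endo attack of the carboxylate oxygen on the allene terminus, and the ring itself fixes the geometry of the tetrasubstituted C7=C11 alkene (C12 cis to C6). The new C6 stereocentre is controlled by the propargylic stereocentre of 14 through a central-to-axial-to-central relay: two anti events put the lactone oxygen on the side opposite the departed mesylate, so the (R)-mesylate gives the (Ra)-allene and then the C6 configuration of the target. The step needs regioselectivity (oxygen to C6, iodine to C7), secured by the five-membered ring and the polarisation of the iodonium; chemoselectivity, secured by the inertness of the 2-bromoalkene towards zerovalent palladium at or below room temperature and towards iodine; and stereochemical fidelity, secured by the electron-withdrawing epoxide next to C6, which disfavours an open allyl-type cation. The epoxides are shielded from acid by 2,6-lutidine and NaHCO3 and from palladium by CO saturation and the short contact time before the iodine quench.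

Step 13
Reactants: 16 (5R)-4-iodobutenolide
Product: 17 8-methylidene macrocycle (1R,4R,5R,6S,10R)-1,10:4,5-diepoxy-13-[(4-methoxyphenyl)methoxy]-8-methylidenegermacr-7(11)-en-12,6-olide
Conditions: Pd(PPh3)4 (10 mol %), Me3SnSnMe3 (1.05 equiv), 1,4-dioxane (2 mM), 100 °C
Reagents that add atoms: none
Why: In the Stille–Kelly coupling zerovalent palladium inserts into the C7–I bond and hexamethylditin stannylates it, then insertion into the C8–Br bond and intramolecular Stille coupling close the ten-membered ring at C7–C8 under high dilution without creating or touching a stereocentre.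

Step 14
Reactants: 17 8-methylidene macrocycle
Product: 18 8-oxo macrocycle (1R,4R,5R,6S,10R)-1,10:4,5-diepoxy-13-[(4-methoxyphenyl)methoxy]-8-oxogermacr-7(11)-en-12,6-olide
Conditions: OsO4 (2 mol %), NaIO4, 2,6-lutidine, 1,4-dioxane/H2O, rt; used crude
Reagents that add atoms: sodium periodate, [Na+].[O-]I(=O)(=O)=O (ketone oxygen, relayed by OsO4)
Why: In the Lemieux–Johnson oxidation the 1,1-disubstituted C8 methylidene is the only alkene open to osmylation, since the butenolide alkene is tetrasubstituted and electron-poor, and periodate cleaves the diol to the C8 ketone.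

Step 15
Reactants: 18 8-oxo macrocycle
Product: 19 (8S)-alcohol (1R,4R,5R,6S,8S,10R)-1,10:4,5-diepoxy-8-hydroxy-13-[(4-methoxyphenyl)methoxy]germacr-7(11)-en-12,6-olide
Conditions: (R)-2-methyl-CBS-oxazaborolidine (0.5 equiv), BH3·SMe2, CH2Cl2, −40 °C; then MeOH
Reagents that add atoms: none
Why: In the Corey–Bakshi–Shibata reduction the ketone binds the (R)-oxazaborolidine with the large sp2 carbon C7 away from the catalyst, so hydride should reach the face that gives the (8S)-alcohol under non-basic conditions that spare the acidic C6–H.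

Step 16
Reactants: 19 (8S)-alcohol, 20 tigloyl chloride
Product: 21 8-O-tigloyl 13-O-PMB ether (1R,4R,5R,6S,8S,10R)-1,10:4,5-diepoxy-13-[(4-methoxyphenyl)methoxy]-8-[(2E)-2-methylbut-2-enoyloxy]germacr-7(11)-en-12,6-olide
Conditions: pyridine, DMAP (cat.), CH2Cl2, 0 °C to rt
Reagents that add atoms: none
Why: DMAP-catalysed acylation of the secondary alcohol by the acid chloride retains the C8 configuration and the E geometry of the tiglate, and the weak base avoids deprotonation at C6.

Step 17
Reactants: 21 8-O-tigloyl 13-O-PMB ether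
Product: 22 CNP0111480.1
Conditions: DDQ, CH2Cl2/pH 7 phosphate buffer, 0 °C
Reagents that add atoms: none
Why: Oxidative cleavage of the 4-methoxybenzyl ether by DDQ (hydride abstraction, then hydrolysis of the hemiacetal) is neutral and should leave both epoxides, the butenolide and the tiglate intact.

Compound list
1 | geranyl acetate, (2E)-3,7-dimethylocta-2,6-dien-1-yl acetate | CC(=O)OC/C=C(\C)CCC=C(C)C | starting material
2 | (2E,6E)-8-hydroxy-3,7-dimethylocta-2,6-dien-1-yl acetate | CC(=O)OC/C=C(\C)CC/C=C(\C)CO | intermediate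
3 | (2E,6E)-8-bromo-3,7-dimethylocta-2,6-dien-1-yl acetate | CC(=O)OC/C=C(\C)CC/C=C(\C)CBr | intermediate
4 | ethynyltrimethylsilane | C#C[Si](C)(C)C | starting material
5 | (2E,6E)-3,7-dimethyl-10-(trimethylsilyl)deca-2,6-dien-9-yn-1-yl acetate | CC(=O)OC/C=C(\C)CC/C=C(\C)CC#C[Si](C)(C)C | intermediate
6 | (2E,6E)-3,7-dimethyldeca-2,6-dien-9-yn-1-yl acetate | CC(=O)OC/C=C(\C)CC/C=C(\C)CC#C | intermediate
7 | (2E,6E)-9-bromo-3,7-dimethyldeca-2,6,9-trien-1-yl acetate | CC(=O)OC/C=C(\C)CC/C=C(\C)CC(Br)=C | intermediate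
8 | (2E,6E)-9-bromo-3,7-dimethyldeca-2,6,9-trien-1-ol | C=C(Br)C/C(C)=C/CC/C(C)=C/CO | intermediate
9 | {(2R,3R)-3-[(3E)-6-bromo-4-methylhepta-3,6-dien-1-yl]-3-methyloxiran-2-yl}methanol | C=C(Br)C/C(C)=C/CC[C@@]1(C)O[C@@H]1CO | intermediate
10 | [(2R,3R)-3-{2-[(2R,3R)-3-(2-bromoprop-2-en-1-yl)-3-methyloxiran-2-yl]ethyl}-3-methyloxiran-2-yl]methanol | C=C(Br)C[C@@]1(C)O[C@@H]1CC[C@@]1(C)O[C@@H]1CO | intermediate
11 | (2S,3R)-3-{2-[(2R,3R)-3-(2-bromoprop-2-en-1-yl)-3-methyloxiran-2-yl]ethyl}-3-methyloxirane-2-carbaldehyde | C=C(Br)C[C@@]1(C)O[C@@H]1CC[C@@]1(C)O[C@@H]1C=O | intermediate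
12 | 4-methoxybenzyl propargyl ether, 1-methoxy-4-[(prop-2-yn-1-yloxy)methyl]benzene | C#CCOCc1ccc(OC)cc1 | starting material
13 | (1R)-1-[(2R,3R)-3-{2-[(2R,3R)-3-(2-bromoprop-2-en-1-yl)-3-methyloxiran-2-yl]ethyl}-3-methyloxiran-2-yl]-4-[(4-methoxyphenyl)methoxy]but-2-yn-1-ol (carbinol anti to the adjacent epoxide oxygen) | C=C(Br)C[C@@]1(C)O[C@@H]1CC[C@@]1(C)O[C@@H]1[C@H](O)C#CCOCc1ccc(OC)cc1 | intermediate
14 | (1R)-1-[(2R,3R)-3-{2-[(2R,3R)-3-(2-bromoprop-2-en-1-yl)-3-methyloxiran-2-yl]ethyl}-3-methyloxiran-2-yl]-4-[(4-methoxyphenyl)methoxy]but-2-yn-1-yl methanesulfonate | C=C(Br)C[C@@]1(C)O[C@@H]1CC[C@@]1(C)O[C@@H]1[C@H](OS(C)(=O)=O)C#CCOCc1ccc(OC)cc1 | intermediate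
15 | (Ra)-4-[(2R,3R)-3-{2-[(2R,3R)-3-(2-bromoprop-2-en-1-yl)-3-methyloxiran-2-yl]ethyl}-3-methyloxiran-2-yl]-2-{[(4-methoxyphenyl)methoxy]methyl}buta-2,3-dienoic acid | C=C(Br)C[C@@]1(C)O[C@@H]1CC[C@@]1(C)O[C@@H]1C([H])=[C@@]=C(C(O)=O)COCc1ccc(OC)cc1 | intermediate (not isolated)
16 | (5R)-5-[(2R,3R)-3-{2-[(2R,3R)-3-(2-bromoprop-2-en-1-yl)-3-methyloxiran-2-yl]ethyl}-3-methyloxiran-2-yl]-4-iodo-3-{[(4-methoxyphenyl)methoxy]methyl}furan-2(5H)-one (same spatial arrangement at C6 as the target; R only because iodine raises the priority of C7) | C=C(Br)C[C@@]1(C)O[C@@H]1CC[C@@]1(C)O[C@@H]1[C@H]1OC(=O)C(COCc2ccc(OC)cc2)=C1I | intermediate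
17 | (1R,4R,5R,6S,10R)-1,10:4,5-diepoxy-13-[(4-methoxyphenyl)methoxy]-8-methylidenegermacr-7(11)-en-12,6-olide | C=C1C[C@@]2(C)O[C@@H]2CC[C@@]2(C)O[C@@H]2[C@H]2OC(=O)C(COCc3ccc(OC)cc3)=C12 | intermediate
18 | (1R,4R,5R,6S,10R)-1,10:4,5-diepoxy-13-[(4-methoxyphenyl)methoxy]-8-oxogermacr-7(11)-en-12,6-olide | O=C1C[C@@]2(C)O[C@@H]2CC[C@@]2(C)O[C@@H]2[C@H]2OC(=O)C(COCc3ccc(OC)cc3)=C12 | intermediate
19 | (1R,4R,5R,6S,8S,10R)-1,10:4,5-diepoxy-8-hydroxy-13-[(4-methoxyphenyl)methoxy]germacr-7(11)-en-12,6-olide | O[C@H]1C[C@@]2(C)O[C@@H]2CC[C@@]2(C)O[C@@H]2[C@H]2OC(=O)C(COCc3ccc(OC)cc3)=C12 | intermediate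
20 | tigloyl chloride, (2E)-2-methylbut-2-enoyl chloride | C/C=C(\C)C(Cl)=O | starting material
21 | (1R,4R,5R,6S,8S,10R)-1,10:4,5-diepoxy-13-[(4-methoxyphenyl)methoxy]-8-[(2E)-2-methylbut-2-enoyloxy]germacr-7(11)-en-12,6-olide | C/C=C(\C)C(=O)O[C@H]1C[C@@]2(C)O[C@@H]2CC[C@@]2(C)O[C@@H]2[C@H]2OC(=O)C(COCc3ccc(OC)cc3)=C12 | intermediate
22 | CNP0111480.1, (1R,4R,5R,6S,8S,10R)-1,10:4,5-diepoxy-13-hydroxy-8-[(2E)-2-methylbut-2-enoyloxy]germacr-7(11)-en-12,6-olide | C/C=C(\C)C(=O)O[C@H]1C[C@@]2(C)O[C@@H]2CC[C@@]2(C)O[C@@H]2[C@H]2OC(=O)C(CO)=C12 | target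

Total step count: 17. Longest linear sequence: 17 steps (1 to 22; compounds 4, 12 and 20 are purchased and enter directly).

Steps most likely to fail

Step 12. The zerovalent palladium may ionise the epoxide that lies next to the freshly formed allene (SN2′ opening to a dienylpalladium alkoxide) before the iodine quench, and the allenoic acid may lose configurational purity in the flask. The fallback keeps both trisubstituted alkenes through the palladium and iodine events and epoxidises afterwards; it sets out from 8 and comes back to the route at 16. Compound 8 is oxidised with MnO2 to (2E,6E)-9-bromo-3,7-dimethyldeca-2,6,9-trienal F1. Lithiated 12 adds to it to give racemic (5E,9E)-12-bromo-1-[(4-methoxyphenyl)methoxy]-6,10-dimethyltrideca-5,9,12-trien-2-yn-4-ol F2. A Sharpless kinetic resolution (Ti(OiPr)4, L-(+)-diisopropyl tartrate, about 0.6 equivalents of t-BuOOH) should epoxidise the (4R)-enantiomer and leave (4S,5E,9E)-12-bromo-1-[(4-methoxyphenyl)methoxy]-6,10-dimethyltrideca-5,9,12-trien-2-yn-4-ol F3. Mesylation gives its methanesulfonate F4. The same hydroxycarbonylation, kept at or below room temperature, should then give the epoxide-free vinylallenoic acid (Ra,5E,9E)-12-bromo-2-{[(4-methoxyphenyl)methoxy]methyl}-6,10-dimethyltrideca-2,3,5,9,12-pentaenoic acid F5, and iodolactonisation at 0 °C the dienyl iodobutenolide (5R)-5-[(1E,5E)-8-bromo-2,6-dimethylnona-1,5,8-trien-1-yl]-4-iodo-3-{[(4-methoxyphenyl)methoxy]methyl}furan-2(5H)-one F6. A double Shi epoxidation of the two E-trisubstituted alkenes (D-fructose-derived ketone, KHSO5, K2CO3) installs both (R,R)-oxiranes under catalyst control and gives 16.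

Step 13. Intermolecular coupling, oligomerisation and protodestannylation may outrun the slow intramolecular transmetalation at the hindered tetrasubstituted alkenylstannane, and the bromoalkene may be stannylated as well. The fallback separates the two events and moves the ring closure from palladium to copper; it sets out from 16 and comes back at 17. The C–I bond alone is stannylated (Pd(PPh3)4, Me3SnSnMe3, toluene, 60 °C) and (5R)-5-[(2R,3R)-3-{2-[(2R,3R)-3-(2-bromoprop-2-en-1-yl)-3-methyloxiran-2-yl]ethyl}-3-methyloxiran-2-yl]-3-{[(4-methoxyphenyl)methoxy]methyl}-4-(trimethylstannyl)furan-2(5H)-one F7 is isolated. The ring is then closed by a CuCl-mediated alkenylstannane–alkenyl bromide coupling (stoichiometric CuCl, DMF, high dilution), which gives 17.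

Step 15. Hydride delivery may be governed by the conformation of the macrocycle and not by the catalyst (poor or reversed facial selectivity), and the β-acyl butenolide, which is also a β,γ-epoxy ketone, may epimerise at C6 or open an epoxide by elimination if the reduction is slow. The fallback uses substrate control and corrects the configuration during esterification; it sets out from 18 and comes back at 21. A Luche reduction (NaBH4, CeCl3·7H2O, MeOH, −78 °C) should follow the conformational bias of the ring; if it gives 19, step 16 follows as written. If it gives the epimer (1R,4R,5R,6S,8R,10R)-1,10:4,5-diepoxy-8-hydroxy-13-[(4-methoxyphenyl)methoxy]germacr-7(11)-en-12,6-olide F8, a Mitsunobu esterification with tiglic acid (PPh3, diisopropyl azodicarboxylate) inverts C8 and installs the tiglate in one operation, which gives 21.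

Further compounds
F1 | step 12 | (2E,6E)-9-bromo-3,7-dimethyldeca-2,6,9-trienal | C=C(Br)C/C(C)=C/CC/C(C)=C/C=O
F2 | step 12 | rac-(5E,9E)-12-bromo-1-[(4-methoxyphenyl)methoxy]-6,10-dimethyltrideca-5,9,12-trien-2-yn-4-ol | C=C(Br)C/C(C)=C/CC/C(C)=C/C(O)C#CCOCc1ccc(OC)cc1
F3 | step 12 | (4S,5E,9E)-12-bromo-1-[(4-methoxyphenyl)methoxy]-6,10-dimethyltrideca-5,9,12-trien-2-yn-4-ol | C=C(Br)C/C(C)=C/CC/C(C)=C/[C@H](O)C#CCOCc1ccc(OC)cc1
F4 | step 12 | (4S,5E,9E)-12-bromo-1-[(4-methoxyphenyl)methoxy]-6,10-dimethyltrideca-5,9,12-trien-2-yn-4-yl methanesulfonate | C=C(Br)C/C(C)=C/CC/C(C)=C/[C@H](OS(C)(=O)=O)C#CCOCc1ccc(OC)cc1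
F5 | step 12 | (Ra,5E,9E)-12-bromo-2-{[(4-methoxyphenyl)methoxy]methyl}-6,10-dimethyltrideca-2,3,5,9,12-pentaenoic acid | C=C(Br)C/C(C)=C/CC/C(C)=C/C([H])=[C@@]=C(C(O)=O)COCc1ccc(OC)cc1
F6 | step 12 | (5R)-5-[(1E,5E)-8-bromo-2,6-dimethylnona-1,5,8-trien-1-yl]-4-iodo-3-{[(4-methoxyphenyl)methoxy]methyl}furan-2(5H)-one | C=C(Br)C/C(C)=C/CC/C(C)=C/[C@H]1OC(=O)C(COCc2ccc(OC)cc2)=C1I
F7 | step 13 | (5R)-5-[(2R,3R)-3-{2-[(2R,3R)-3-(2-bromoprop-2-en-1-yl)-3-methyloxiran-2-yl]ethyl}-3-methyloxiran-2-yl]-3-{[(4-methoxyphenyl)methoxy]methyl}-4-(trimethylstannyl)furan-2(5H)-one | C=C(Br)C[C@@]1(C)O[C@@H]1CC[C@@]1(C)O[C@@H]1[C@H]1OC(=O)C(COCc2ccc(OC)cc2)=C1[Sn](C)(C)C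
F8 | step 15 | (1R,4R,5R,6S,8R,10R)-1,10:4,5-diepoxy-8-hydroxy-13-[(4-methoxyphenyl)methoxy]germacr-7(11)-en-12,6-olide | O[C@@H]1C[C@@]2(C)O[C@@H]2CC[C@@]2(C)O[C@@H]2[C@H]2OC(=O)C(COCc3ccc(OC)cc3)=C12
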